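**Assumption:** "Fertidin" is taken to be exactly the given SMILES, i.e. jaeschkeanadiol 6-O-p-anisate, (1R,4R,5S,6S) in daucane numbering = (3R,3aS,4S,8aR) in azulene numbering.

## Retrosynthetic overview

1. Ester C–O: target ⇒ jaeschkeanadiol + p-anisoyl chloride (selective acylation of the secondary OH).
2. Seven-membered ring formed last by RCM (C8=C9) of an allyl/methallyl diene on a fully substituted cyclopentane.
3. C4 carbinol by i-Pr–Ce addition to the cyclopentanone; C5–C6 bond and both stereocentres by anti-aldol of a regiodefined enolate with 3-methylbut-3-enal.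
4. Quaternary C1 by conjugate methylation of (S)-3-allyl-4-silyloxycyclopentenone trans to OTBS. The OTBS centre comes from commercial (S)-4-TBSO-cyclopentenone and is sacrificial (removed by E1cB, then CuH).
5. Ring order: cyclopentane (chiral pool) first, cycloheptene second. Stereocentres: C1 in step 3, C5 and C6 in step 5, C4 in step 8.

## Forward route

**Step 1**
Reactants: 1 (S)-4-(tert-butyldimethylsilyloxy)cyclopent-2-en-1-one; 2 allylmagnesium bromide; 3 chlorotrimethylsilane
Product: 4 (3S,4S)-3-allyl-4-(TBSO)-1-(TMSO)cyclopent-1-ene (trans)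
Conditions: allylMgBr, CuBr·SMe2, TMSCl, THF, −78 °C; Et3N quench
Reagents that add atoms: allylmagnesium bromide, C=CC[Mg]Br; chlorotrimethylsilane, C[Si](C)(C)Cl
Why: TMSCl-accelerated allylcopper 1,4-addition anti to OTBS gives the regiodefined silyl enol ether; the new C3 centre is erased in step 2.

**Step 2**
Reactants: 4
Product: 5 (S)-3-allyl-4-(TBSO)cyclopent-2-en-1-one
Conditions: Pd(OAc)2 (1.05 equiv), MeCN, rt
Reagents that add atoms: none
Why: Saegusa–Ito dehydrogenation of the silyl enol ether regenerates the enone with allyl on the β-carbon; the OTBS stereocentre is untouched.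

**Step 3**
Reactants: 5; 6 methyllithium (as Me2CuLi); 3 chlorotrimethylsilane
Product: 7 (3R,4S)-3-allyl-4-(TBSO)-3-methyl-1-(TMSO)cyclopent-1-ene
Conditions: Me2CuLi (MeLi, CuI), TMSCl, Et2O/THF, −78 → −40 °C; Et3N
Reagents that add atoms: methyllithium, [Li]C; chlorotrimethylsilane, C[Si](C)(C)Cl
Why: Gilman conjugate addition anti to the vicinal OTBS sets quaternary C1 (Me trans, allyl cis to OTBS); the enolate is trapped regiospecifically toward C5.

**Step 4**
Reactants: 8 3-methylbut-3-en-1-ol
Product: 9 3-methylbut-3-enal
Conditions: Dess–Martin periodinane, NaHCO3, CH2Cl2, 0 °C; cold solution used at once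
Reagents that add atoms: none
Why: Mild DMP oxidation gives the β,γ-unsaturated aldehyde without isomerisation to prenal.

**Step 5**
Reactants: 7; 9
Product: 10 (2S,3R,4S)-3-allyl-4-(TBSO)-2-[(1S)-1-hydroxy-3-methylbut-3-en-1-yl]-3-methylcyclopentan-1-one
Conditions: MeLi, THF, 0 °C (Li enolate); then 9, −78 °C; AcOH quench at −78 °C
Reagents that add atoms: none beyond reactant 9 (C=C(C)CC=O)
Why: Zimmerman–Traxler aldol of the cyclic (E)-enolate gives the anti adduct (C6 S). The aldehyde adds to the face opposite the allyl group, which is held pseudo-axial by its cis-vicinal OTBS, so the side chain ends cis to Me (C5 S). I expect useful but not complete selectivity here; minor isomers are removed by chromatography.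

**Step 6**
Reactants: 10
Product: 11 (4S,5S)-4-allyl-5-[(1S)-1-hydroxy-3-methylbut-3-en-1-yl]-4-methylcyclopent-2-en-1-one
Conditions: DBU, CH2Cl2, −20 → 0 °C
Reagents that add atoms: none
Why: E1cB loss of silanolate through the unhindered C3 methylene removes the control element; the hindered C5–H is much slower to enolise.

**Step 7**
Reactants: 11
Product: 12 (2S,3R)-3-allyl-2-[(1S)-1-hydroxy-3-methylbut-3-en-1-yl]-3-methylcyclopentan-1-one
Conditions: [(Ph3P)CuH]6 (Stryker), benzene, H2O (few equiv), rt
Reagents that add atoms: none (H only)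
Why: CuH 1,4-reduction touches only the enone; the copper enolate lies toward C3, so C5 is not epimerised and the isolated alkenes survive.

**Step 8**
Reactants: 12; 13 isopropylmagnesium chloride
Product: 14 (1R,2S,3R)-3-allyl-2-[(1S)-1-hydroxy-3-methylbut-3-en-1-yl]-3-methyl-1-(propan-2-yl)cyclopentan-1-ol
Conditions: i-PrMgCl/CeCl3 (3.5 equiv), THF, −78 → −20 °C
Reagents that add atoms: isopropylmagnesium chloride, CC(C)[Mg]Cl
Why: Organocerium 1,2-addition suppresses enolisation and β-hydride reduction; attack anti to the C5 side chain puts i-Pr trans and OH cis to it (C4 R).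

**Step 9**
Reactants: 14
Product: 15 jaeschkeanadiol, (3R,3aS,4S,8aR)-6,8a-dimethyl-3-(propan-2-yl)-1,2,3,3a,4,5,8,8a-octahydroazulene-3,4-diol
Conditions: Grubbs II (5–10 mol %), CH2Cl2 (2 mM), 40 °C
Reagents that add atoms: none (ethylene lost)
Why: RCM of the allyl and methallyl arms closes the trans-fused seven-membered ring with the trisubstituted C8=C9 olefin; no stereocentre is touched.

**Step 10**
Reactants: 15; 16 4-methoxybenzoyl chloride
Product: 17 Fertidin (target)
Conditions: p-anisoyl chloride, DMAP, Et3N, CH2Cl2, rt → 40 °C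
Reagents that add atoms: 4-methoxybenzoyl chloride, COc1ccc(C(=O)Cl)cc1
Why: DMAP-catalysed acylation takes the secondary 6-OH only; the tertiary 4-OH is inert.

## Compound list

1 | (S)-4-(tert-butyldimethylsilyloxy)cyclopent-2-en-1-one | O=C1C=C[C@@H](O[Si](C)(C)C(C)(C)C)C1 | starting material
2 | allylmagnesium bromide | C=CC[Mg]Br | starting material (reagent)
3 | chlorotrimethylsilane | C[Si](C)(C)Cl | starting material (reagent)
4 | (3S,4S)-3-allyl-4-(TBSO)-1-(TMSO)cyclopent-1-ene | C[Si](C)(C)OC1=C[C@H](CC=C)[C@@H](O[Si](C)(C)C(C)(C)C)C1 | intermediate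
5 | (S)-3-allyl-4-(TBSO)cyclopent-2-en-1-one | O=C1C=C(CC=C)[C@@H](O[Si](C)(C)C(C)(C)C)C1 | intermediate
6 | methyllithium (used as Me2CuLi) | [Li]C | starting material (reagent)
7 | (3R,4S)-3-allyl-4-(TBSO)-3-methyl-1-(TMSO)cyclopent-1-ene | C[Si](C)(C)OC1=C[C@@](C)(CC=C)[C@@H](O[Si](C)(C)C(C)(C)C)C1 | intermediate
8 | 3-methylbut-3-en-1-ol | C=C(C)CCO | starting material
9 | 3-methylbut-3-enal | C=C(C)CC=O | intermediate
10 | (2S,3R,4S)-3-allyl-4-(TBSO)-2-[(1S)-1-hydroxy-3-methylbut-3-enyl]-3-methylcyclopentan-1-one | C=C(C)C[C@H](O)[C@H]1C(=O)C[C@H](O[Si](C)(C)C(C)(C)C)[C@]1(C)CC=C | intermediate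
11 | (4S,5S)-4-allyl-5-[(1S)-1-hydroxy-3-methylbut-3-enyl]-4-methylcyclopent-2-en-1-one | C=C(C)C[C@H](O)[C@H]1C(=O)C=C[C@]1(C)CC=C | intermediate
12 | (2S,3R)-3-allyl-2-[(1S)-1-hydroxy-3-methylbut-3-enyl]-3-methylcyclopentan-1-one | C=C(C)C[C@H](O)[C@H]1C(=O)CC[C@]1(C)CC=C | intermediate
13 | isopropylmagnesium chloride | CC(C)[Mg]Cl | starting material (reagent)
14 | (1R,2S,3R)-3-allyl-2-[(1S)-1-hydroxy-3-methylbut-3-enyl]-3-methyl-1-isopropylcyclopentan-1-ol | C=C(C)C[C@H](O)[C@H]1[C@](O)(C(C)C)CC[C@]1(C)CC=C | intermediate
15 | jaeschkeanadiol | O[C@H]1CC(C)=CC[C@@]2(C)CC[C@@](O)(C(C)C)[C@H]12 | intermediate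
16 | 4-methoxybenzoyl chloride | COc1ccc(C(=O)Cl)cc1 | starting material
17 | Fertidin | COc1ccc(C(=O)O[C@H]2CC(C)=CC[C@@]3(C)CC[C@@](O)(C(C)C)[C@H]23)cc1 | target

## Step count

Total steps: 10. Longest linear sequence: 9 (steps 1–3, 5–10 from compound 1); step 4 is a one-step side branch.

## Three steps most likely to fail, with fallbacks

1. **Step 5 (aldol).** The enolate is hindered next to the quaternary carbon, the aldehyde is enolisable and isomerisation-prone, and two stereocentres are set at once; the C5 facial preference rests on a conformational argument, not on precedent. Fallback: invert the order of bond formation. Install the C5 side chain first on a 4-substituted cyclopent-2-enone (α′-aldol of 3-ethoxycyclopentenone, then Stork–Danheiser transposition). Then build C1 by α′-methylation and α′-allylation trans to that substituent, and move the carbonyl to C4 by Wharton transposition. If only C6 is the problem, oxidise C6 after step 8 and reduce with Me4NBH(OAc)3, using the 4-OH to direct 1,3-anti delivery.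

2. **Step 3 (quaternary centre).** Cuprate addition to a β,β-disubstituted enone flanked by OTBS, with an acidic doubly allylic CH2, may be slow or give deprotonation. Fallback: switch from substrate to catalyst control. Cu–NHC-catalysed asymmetric conjugate addition of Me3Al to 3-allylcyclopent-2-enone (from 3-ethoxycyclopentenone + allylMgBr), trapped as the TMS enol ether, gives the des-silyloxy analogue of 7. This deletes steps 1–2 and 6–7 but gives up the OTBS bias on the C5 face in the aldol.

3. **Step 8 (i-Pr addition).** The ketone is hindered and enolisable, and the free β-hydroxyl invites retro-aldol. Fallback: change both order and nucleophile. Protect 6-OH as TES, do the RCM first, add 2-propenylcerium (sp2, less basic) to the rigid trans-fused bicyclic ketone from the face anti to the angular methyl, then reduce the isopropenyl group by hydroxyl-directed hydrogenation (Crabtree) and deprotect.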